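**Retrosynthetic overview**

1. Feature used: the oxane ring (O1, C2 gem-dimethyl, C3–Br, C5–OH, C6) and the cyclohexane (C4'(Me)–Br and C5'–Cl trans-diaxial, ring anchored by the equatorial C1' substituent) each hold a Markovnikov anti adduct of a trisubstituted alkene (O1–C2/C3–Br and C4'–X/C5'–Y).
2. C4'–Br goes back to a tertiary C4'–OH (retention through a chlorine-bridged ion) and C5'–Cl to an oxirane across C4'/C5', which comes from the ring bromohydrin (C5'–Br, C4'–OH); C5' is thus inverted twice.
3. Key disconnection: O1–C2, C3–Br, C5'–Br and C4'–OH are removed together, giving a diene diol monoacetate that takes up two Br+ in one flask.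
4. The diene diol comes from (S)-limonene: C10 hydroxylation, Sharpless epoxidation and hydride opening (C6), oxidation and chelation-controlled allylation (C5), cross-metathesis to the prenyl terminus (C2, C3).
5. Ring order: the cyclohexene ring is bought with limonene; the oxane closes in step 8 (O1–C2); an oxirane on C4'/C5' is closed in step 9 and opened in step 10.

Key step: step 8

Atom labels used below: oxane O1, C2 (CMe2), C3 (CHBr), C4, C5 (CHOH), C6 (CMe); cyclohexane C1' (on C6), C2', C3', C4' (CMeBr), C5' (CHCl), C6'.
Assumption: (S)-(−)-limonene of high enantiomeric purity is used, and the tartrate in step 2 is assigned from the Sharpless face rule (L-(+)-tartrate gives the 2S epoxy alcohol), which points to the D-(−)-ester for the C6 configuration of the target.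

**Route**

Step 1
Reactants: 1 (S)-(−)-limonene
Product: 4 (S)-p-mentha-1,8-dien-10-ol, via allyllithium 2 (not isolated), via dimethyl allylboronate 3 (not isolated)
Conditions: n-BuLi, TMEDA, hexane, 0 °C to rt; B(OMe)3, Et2O, −78 °C to rt; 30% H2O2, aq NaOH, 0 °C
Reagents that add atoms: hydrogen peroxide, OO
Why: Allylic metalation–borylation–oxidation: the n-BuLi/TMEDA base removes a proton from the isopropenyl methyl group to give a 2-substituted allyllithium with equivalent termini, which is borylated and then oxidised with carbon-to-oxygen migration, so the CH2OH group (the future C5) appears without touching the C1' stereocentre or the ring alkene.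

Step 2
Reactants: 4 (S)-p-mentha-1,8-dien-10-ol
Product: 5 (4S,8R)-8,9-epoxy-p-menth-1-en-10-ol
Conditions: Ti(OiPr)4 (10 mol %), D-(−)-diisopropyl tartrate (12 mol %), t-BuOOH, 4 Å MS, CH2Cl2, −20 °C
Reagents that add atoms: tert-butyl hydroperoxide, CC(C)(C)OO
Why: Sharpless asymmetric epoxidation of a 2-substituted allylic alcohol under reagent control: the ring alkene has no hydroxyl to bind titanium and stays, and since L-(+)-tartrate delivers oxygen to the face that makes C2 of a 2-substituted glycidol S, the D-(−)-ester should give the 8R oxirane carbon drawn here, which becomes C6.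

Step 3
Reactants: 5 (4S,8R)-8,9-epoxy-p-menth-1-en-10-ol
Product: 6 (2R)-2-[(1S)-4-methylcyclohex-3-en-1-yl]propane-1,2-diol
Conditions: LiAlH4, THF, 0 °C to rt; aq NaOH work-up
Reagents that add atoms: none
Why: Hydride opening of the epoxide (SN2) at its unsubstituted CH2, the only accessible carbon because the other is quaternary, turns that carbon into the C6 methyl and leaves the C6–O bond, and so the configuration set in step 2, untouched.

Step 4
Reactants: 6 (2R)-2-[(1S)-4-methylcyclohex-3-en-1-yl]propane-1,2-diol
Product: 7 (2R)-2-hydroxy-2-[(1S)-4-methylcyclohex-3-en-1-yl]propanal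
Conditions: TEMPO (10 mol %), PhI(OAc)2 (1.1 equiv), CH2Cl2, 0 °C to rt; used crude
Reagents that add atoms: none
Why: TEMPO/PhI(OAc)2 (oxoammonium) oxidation converts only the primary carbinol, the tertiary hydroxyl having no carbinol hydrogen, and the α-carbon is quaternary so nothing can epimerise; the sensitive α-hydroxy aldehyde is used at once.

Step 5
Reactants: 7 (2R)-2-hydroxy-2-[(1S)-4-methylcyclohex-3-en-1-yl]propanal; 8 allyl bromide
Product: 10 (2R,3R)-2-[(1S)-4-methylcyclohex-3-en-1-yl]hex-5-ene-2,3-diol, via allylindium dibromide 9 (not isolated)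
Conditions: In powder, THF/H2O (1:1), rt
Reagents that add atoms: none
Why: Barbier allylation with indium in water under Cram chelation control: the metal ties the aldehyde oxygen to the free C6 hydroxyl, and the allyl group adds to the carbonyl face flanked by the small C6 methyl, away from the cyclohexenyl group, which sets C5 as R.

Step 6
Reactants: 10 (2R,3R)-2-[(1S)-4-methylcyclohex-3-en-1-yl]hex-5-ene-2,3-diol; 11 2-methyl-2-butene
Product: 12 (2R,3R)-6-methyl-2-[(1S)-4-methylcyclohex-3-en-1-yl]hept-5-ene-2,3-diol
Conditions: second-generation Grubbs catalyst (3 mol %), 2-methyl-2-butene (excess)/CH2Cl2, 35 °C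
Reagents that add atoms: none
Why: Olefin cross-metathesis in excess 2-methyl-2-butene exchanges the terminal CH2 of the vinyl group for an isopropylidene unit (propene leaves), the trisubstituted ring alkene being too hindered to enter the catalytic cycle and the free diol being tolerated, so the prenyl terminus C3=C2(Me)2 is installed without change at any stereocentre.

Step 7
Reactants: 12 (2R,3R)-6-methyl-2-[(1S)-4-methylcyclohex-3-en-1-yl]hept-5-ene-2,3-diol
Product: 13 (2R,3R)-2-hydroxy-6-methyl-2-[(1S)-4-methylcyclohex-3-en-1-yl]hept-5-en-3-yl acetate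
Conditions: Ac2O, pyridine, DMAP (cat.), CH2Cl2, 0 °C to rt
Reagents that add atoms: acetic anhydride, CC(=O)OC(C)=O
Why: Acylation (Ac2O/pyridine) discriminates the secondary C5 hydroxyl from the tertiary C6 hydroxyl on steric grounds, and the acetate removes the C5 oxygen as a competitor (5-endo closure to a tetrahydrofuran) in the next step.

Step 8
Reactants: 13 (2R,3R)-2-hydroxy-6-methyl-2-[(1S)-4-methylcyclohex-3-en-1-yl]hept-5-en-3-yl acetate
Product: 15 (2R,3R,5R)-5-bromo-2-[(1S,3R,4R)-3-bromo-4-hydroxy-4-methylcyclohexyl]-2,6,6-trimethyloxan-3-yl acetate, via bromo-oxane alkene 14 (not isolated)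
Conditions: NBS (1.0 equiv), (CF3)2CHOH, 0 °C, dark; then acetone/H2O (4:1), NBS (1.1 equiv), 0 °C
Reagents that add atoms: N-bromosuccinimide, O=C1CCC(=O)N1Br; water, O
Why: In the non-nucleophilic fluorinated alcohol NBS passes Br+ reversibly to both trisubstituted alkenes, and the ion on C2=C3 is the one consumed, because the C6 hydroxyl can reach its tertiary carbon C2 and opens it there anti to bromine (Markovnikov), which closes the oxane ring by 6-endo attack with formation of O1–C2. This is the familiar NBS bromoetherification of a tertiary alcohol onto a prenyl-type alkene, and the second stage, started by adding water and a second equivalent of NBS, is the NBS–water bromohydrin reaction of limonene-type 1-methylcyclohexenes. C3 is set by the existing C6 centre: the closure runs through a chair with the cyclohexenyl group equatorial and the C6 methyl axial, so anti addition leaves the C3 bromine equatorial and cis to the C6 methyl. C4' and C5' are set together: of the two ring bromonium ions only the one on the face trans to the equatorial C1' substituent can be opened by water at the tertiary C4' along a trans-diaxial, chair-like path, so a single bromohydrin with axial C5'–Br and axial C4'–OH (hydroxyl cis to the C1' substituent) is expected. The step needs 6-endo closure to win over 5-exo closure and over capture of a ring bromonium by the C6 hydroxyl (bridged, cineole-type ether); the positive charge at the tertiary C2, the strain-free chair as against a boat with an axial C1' substituent, and the C5 acetate that withholds the only other oxygen nucleophile are relied on for this. The product carries OH and Br on exactly the faces where the target has Br and Cl, which the next three steps exchange.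

Step 9
Reactants: 15 (2R,3R,5R)-5-bromo-2-[(1S,3R,4R)-3-bromo-4-hydroxy-4-methylcyclohexyl]-2,6,6-trimethyloxan-3-yl acetate
Product: 17 (2R,3R,5R)-5-bromo-2,6,6-trimethyl-2-[(1S,3S,6R)-6-methyl-7-oxabicyclo[4.1.0]heptan-3-yl]oxan-3-ol (oxirane oxygen cis to the oxanyl group), via epoxide acetate 16 (not isolated)
Conditions: K2CO3, MeOH, 0 °C to rt
Reagents that add atoms: none
Why: Base-induced epoxide closure (intramolecular Williamson reaction): the axial C4' alkoxide displaces the antiperiplanar axial C5' bromide with inversion, giving the oxirane with its oxygen cis to the C1' substituent, while methanolysis removes the C5 acetate; the equatorial, neopentyl-type C3 bromide has neither an open backside nor an antiperiplanar hydrogen and should survive.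

Step 10
Reactants: 17 (2R,3R,5R)-5-bromo-2,6,6-trimethyl-2-[(1S,3S,6R)-6-methyl-7-oxabicyclo[4.1.0]heptan-3-yl]oxan-3-ol
Product: 18 (2R,3R,5R)-5-bromo-2-[(1S,3R,4R)-3-chloro-4-hydroxy-4-methylcyclohexyl]-2,6,6-trimethyloxan-3-ol
Conditions: HCl (anhydrous, 2 M in Et2O), CH2Cl2, −40 °C
Reagents that add atoms: hydrogen chloride, Cl
Why: Acid-mediated epoxide opening under the Fürst–Plattner rule: with the C1' substituent equatorial the only trans-diaxial path is attack of chloride at the secondary C5' anti to oxygen, a second inversion that returns C5' to the configuration it had in the bromohydrin (now with axial chlorine) and leaves the axial C4' hydroxyl.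

Step 11
Reactants: 18 (2R,3R,5R)-5-bromo-2-[(1S,3R,4R)-3-chloro-4-hydroxy-4-methylcyclohexyl]-2,6,6-trimethyloxan-3-ol
Product: 19 (2R,3R,5R)-5-bromo-2-[(1S,3R,4R)-4-bromo-3-chloro-4-methylcyclohexyl]-2,6,6-trimethyloxan-3-ol (CNP0151640.1)
Conditions: HBr (anhydrous, excess), CH2Cl2, −40 to 0 °C
Reagents that add atoms: hydrogen bromide, Br
Why: SN1 substitution of the tertiary alcohol with neighbouring-group participation: loss of water from C4' is assisted by the antiperiplanar axial chlorine on C5' (chlorine-bridged ion on the face opposite to the leaving group) and bromide enters axially on the face the water left, which gives net retention and the trans-diaxial Br/Cl pair that is also the more stable C4' epimer (methyl equatorial); any alkene formed by proton loss re-enters through the same ion, and the secondary C5 hydroxyl, next to the quaternary C6, should not ionise under these conditions.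

**Compound list**

1 | (S)-(−)-limonene | C=C(C)[C@H]1CCC(C)=CC1 | starting material
2 | allyllithium from 1 (lithium on the former isopropenyl methyl carbon, TMEDA-solvated) | [Li]CC(=C)[C@H]1CCC(C)=CC1 | intermediate
3 | dimethyl {2-[(1S)-4-methylcyclohex-3-en-1-yl]prop-2-en-1-yl}boronate | COB(OC)CC(=C)[C@H]1CCC(C)=CC1 | intermediate
4 | (S)-p-mentha-1,8-dien-10-ol, 2-[(1S)-4-methylcyclohex-3-en-1-yl]prop-2-en-1-ol | C=C(CO)[C@H]1CCC(C)=CC1 | intermediate
5 | (4S,8R)-8,9-epoxy-p-menth-1-en-10-ol, {(2R)-2-[(1S)-4-methylcyclohex-3-en-1-yl]oxiran-2-yl}methanol | C1O[C@]1([C@H]2CCC(C)=CC2)CO | intermediate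
6 | (2R)-2-[(1S)-4-methylcyclohex-3-en-1-yl]propane-1,2-diol | O[C@](C)([C@H]1CCC(C)=CC1)CO | intermediate
7 | (2R)-2-hydroxy-2-[(1S)-4-methylcyclohex-3-en-1-yl]propanal | O[C@](C)([C@H]1CCC(C)=CC1)C=O | intermediate
8 | allyl bromide | C=CCBr | starting material
9 | allylindium dibromide (simplest formulation of the allylindium reagent) | C=CC[In](Br)Br | intermediate
10 | (2R,3R)-2-[(1S)-4-methylcyclohex-3-en-1-yl]hex-5-ene-2,3-diol | O[C@](C)([C@H]1CCC(C)=CC1)[C@H](O)CC=C | intermediate
11 | 2-methyl-2-butene | CC=C(C)C | starting material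
12 | (2R,3R)-6-methyl-2-[(1S)-4-methylcyclohex-3-en-1-yl]hept-5-ene-2,3-diol | O[C@](C)([C@H]1CCC(C)=CC1)[C@H](O)CC=C(C)C | intermediate
13 | (2R,3R)-2-hydroxy-6-methyl-2-[(1S)-4-methylcyclohex-3-en-1-yl]hept-5-en-3-yl acetate | O[C@](C)([C@H]1CCC(C)=CC1)[C@H](OC(C)=O)CC=C(C)C | intermediate
14 | (2R,3R,5R)-5-bromo-2,6,6-trimethyl-2-[(1S)-4-methylcyclohex-3-en-1-yl]oxan-3-yl acetate | CC1(C)O[C@](C)([C@H]2CCC(C)=CC2)[C@H](OC(C)=O)C[C@H]1Br | intermediate
15 | (2R,3R,5R)-5-bromo-2-[(1S,3R,4R)-3-bromo-4-hydroxy-4-methylcyclohexyl]-2,6,6-trimethyloxan-3-yl acetate | CC1(C)O[C@](C)([C@H]2CC[C@@](C)(O)[C@H](Br)C2)[C@H](OC(C)=O)C[C@H]1Br | intermediate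
16 | (2R,3R,5R)-5-bromo-2,6,6-trimethyl-2-[(1S,3S,6R)-6-methyl-7-oxabicyclo[4.1.0]heptan-3-yl]oxan-3-yl acetate (oxirane oxygen cis to the oxanyl group) | CC1(C)O[C@](C)([C@H]2CC[C@@](C)(O3)[C@@H]3C2)[C@H](OC(C)=O)C[C@H]1Br | intermediate
17 | (2R,3R,5R)-5-bromo-2,6,6-trimethyl-2-[(1S,3S,6R)-6-methyl-7-oxabicyclo[4.1.0]heptan-3-yl]oxan-3-ol (oxirane oxygen cis to the oxanyl group) | CC1(C)O[C@](C)([C@H]2CC[C@@](C)(O3)[C@@H]3C2)[C@H](O)C[C@H]1Br | intermediate
18 | (2R,3R,5R)-5-bromo-2-[(1S,3R,4R)-3-chloro-4-hydroxy-4-methylcyclohexyl]-2,6,6-trimethyloxan-3-ol | CC1(C)O[C@](C)([C@H]2CC[C@@](C)(O)[C@H](Cl)C2)[C@H](O)C[C@H]1Br | intermediate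
19 | (2R,3R,5R)-5-bromo-2-[(1S,3R,4R)-4-bromo-3-chloro-4-methylcyclohexyl]-2,6,6-trimethyloxan-3-ol | CC1(C)O[C@](C)([C@H]2CC[C@@](C)(Br)[C@H](Cl)C2)[C@H](O)C[C@H]1Br | target

**Step count and risks**

Total step count: 11. Longest linear sequence: 11 steps (1 to 19); 8 and 11 are bought and enter in single steps.

Steps most likely to fail:

1. Step 8. In the anhydrous stage Br+ may be shared between the two trisubstituted alkenes, with capture of a ring bromonium by the C6 hydroxyl (bridged ether) or by the solvent, and 5-exo closure or loss of facial control at C3 may intrude. Fallback, from 10 back to 15: the two bromonium events are placed on different intermediates, the ring first.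
   - NBS in aqueous acetone at 0 °C is applied to 10, where the ring alkene is the only electron-rich one (the vinyl group is monosubstituted) and water is in large excess, to give (2R,3R)-2-[(1S,3R,4R)-3-bromo-4-hydroxy-4-methylcyclohexyl]hex-5-ene-2,3-diol F1.
   - Ac2O/pyridine acylates only the secondary hydroxyl, giving (2R,3R)-2-[(1S,3R,4R)-3-bromo-4-hydroxy-4-methylcyclohexyl]-2-hydroxyhex-5-en-3-yl acetate F2.
   - Cross-metathesis with 11 (second-generation Grubbs catalyst) gives (2R,3R)-2-[(1S,3R,4R)-3-bromo-4-hydroxy-4-methylcyclohexyl]-2-hydroxy-6-methylhept-5-en-3-yl acetate F3.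
   - NBS in (CF3)2CHOH at 0 °C then has a single alkene to attack and should give 15 by the same 6-endo chair closure.

2. Step 11. Ionisation at C4' may be diverted to proton loss, to migration of chlorine (opening of the bridged ion at C5') or to return of bromide on the wrong face. Fallback, from 14 (isolated by stopping step 8 after its first stage) back to 19: the tertiary bromide is installed by epoxide opening and the chloride last, using bromine as the neighbouring group.
   - Reagent-controlled Shi epoxidation of the ring alkene on the face trans to the oxanyl group (fructose-derived ketone of the matching enantiomeric series, KHSO5, K2CO3, MeCN/H2O, 0 °C) gives (2R,3R,5R)-5-bromo-2,6,6-trimethyl-2-(6-methyl-7-oxabicyclo[4.1.0]heptan-3-yl)oxan-3-yl acetate with the oxirane oxygen trans to the oxanyl group F4.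
   - HBr in Et2O at −40 °C opens this epimer at the tertiary C4', where Markovnikov and trans-diaxial opening coincide, to give (2R,3R,5R)-5-bromo-2-[(1S,3R,4R)-4-bromo-3-hydroxy-4-methylcyclohexyl]-2,6,6-trimethyloxan-3-yl acetate F5.
   - SOCl2 in CH2Cl2 without base replaces the axial C5' hydroxyl by chloride with retention, the antiperiplanar C4' bromine bridging as the chlorosulfite leaves and chloride opening the bromonium ion at C5' in the diaxial sense, to give the target acetate (2R,3R,5R)-5-bromo-2-[(1S,3R,4R)-4-bromo-3-chloro-4-methylcyclohexyl]-2,6,6-trimethyloxan-3-yl acetate F6.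
   - i-Bu2AlH in CH2Cl2 at −78 °C removes the acetate without base and gives 19.

3. Step 10. Chloride may enter at the tertiary C4' (through a twist-boat or after ring inversion), or the protonated oxirane may rearrange to a ketone by hydride shift. Fallback, from 14 (isolated as above) back to 18: the chlorohydrin is made directly with electrophilic chlorine, without the oxirane.
   - Trichloroisocyanuric acid in acetone/H2O at 0 °C should follow the same course as the bromohydrin reaction (chlorine on the face trans to the C1' substituent, water at C4' trans-diaxially) and give (2R,3R,5R)-5-bromo-2-[(1S,3R,4R)-3-chloro-4-hydroxy-4-methylcyclohexyl]-2,6,6-trimethyloxan-3-yl acetate F7.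
   - i-Bu2AlH in CH2Cl2 at −78 °C cleaves the acetate without closing the chlorohydrin to the oxirane and gives 18.

**Further compounds**

F1 | step 8 | (2R,3R)-2-[(1S,3R,4R)-3-bromo-4-hydroxy-4-methylcyclohexyl]hex-5-ene-2,3-diol | O[C@](C)([C@H]1CC[C@@](C)(O)[C@H](Br)C1)[C@H](O)CC=C
F2 | step 8 | (2R,3R)-2-[(1S,3R,4R)-3-bromo-4-hydroxy-4-methylcyclohexyl]-2-hydroxyhex-5-en-3-yl acetate | O[C@](C)([C@H]1CC[C@@](C)(O)[C@H](Br)C1)[C@H](OC(C)=O)CC=C
F3 | step 8 | (2R,3R)-2-[(1S,3R,4R)-3-bromo-4-hydroxy-4-methylcyclohexyl]-2-hydroxy-6-methylhept-5-en-3-yl acetate | O[C@](C)([C@H]1CC[C@@](C)(O)[C@H](Br)C1)[C@H](OC(C)=O)CC=C(C)C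
F4 | step 11 | (2R,3R,5R)-5-bromo-2,6,6-trimethyl-2-(6-methyl-7-oxabicyclo[4.1.0]heptan-3-yl)oxan-3-yl acetate, oxirane oxygen trans to the oxanyl group | CC1(C)O[C@](C)([C@H]2CC[C@](C)(O3)[C@H]3C2)[C@H](OC(C)=O)C[C@H]1Br
F5 | step 11 | (2R,3R,5R)-5-bromo-2-[(1S,3R,4R)-4-bromo-3-hydroxy-4-methylcyclohexyl]-2,6,6-trimethyloxan-3-yl acetate | CC1(C)O[C@](C)([C@H]2CC[C@@](C)(Br)[C@H](O)C2)[C@H](OC(C)=O)C[C@H]1Br
F6 | step 11 | (2R,3R,5R)-5-bromo-2-[(1S,3R,4R)-4-bromo-3-chloro-4-methylcyclohexyl]-2,6,6-trimethyloxan-3-yl acetate | CC1(C)O[C@](C)([C@H]2CC[C@@](C)(Br)[C@H](Cl)C2)[C@H](OC(C)=O)C[C@H]1Br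
F7 | step 10 | (2R,3R,5R)-5-bromo-2-[(1S,3R,4R)-3-chloro-4-hydroxy-4-methylcyclohexyl]-2,6,6-trimethyloxan-3-yl acetate | CC1(C)O[C@](C)([C@H]2CC[C@@](C)(O)[C@H](Cl)C2)[C@H](OC(C)=O)C[C@H]1Br
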